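**Retrosynthetic overview**
1. Target 14 ⇐ triene-ol 12: both stereocentres (9'S,10'R) are set last, by a hydroxyl-directed, diamine-controlled syn-dihydroxylation of the E-9',10'-alkene.
2. 12 ⇐ allylic bromide 9 + vinylstannane 11 (C8'–C9' bond, allyl–alkenyl Stille coupling); 9 ⇐ geranyl ether 7 by E-selective allylic oxidation and bromination.
3. 7 ⇐ 5 (key step): the C2v-symmetric 4-O-geranyl-2,6-dihydroxybenzaldehyde is desymmetrised by a ketenylidene-ylide acylation/intramolecular Wittig cascade, which builds the pyranone ring and fixes O-7 ether/O-5 phenol with no regiochemical choice.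
4. 5 ⇐ phloroglucinol 1 by formylation and hydrogen-bond-controlled 4-O-alkylation with geranyl bromide 4.
5. Ring order: the benzene ring comes from phloroglucinol; the pyranone ring is the only ring formed (step 3).

Assumption: primed locants number the side chain from OCH2 (C1') to the carbinol carbon C11'; read this way the target is the 2'E,6'E,(9'S,10'R) threo-triol.

**Step 1**
Reactants: 1 phloroglucinol
Product: 3 2,4,6-trihydroxybenzaldehyde, via iminium chloride 2 (not isolated)
Conditions: POCl3 (1.1 equiv), DMF (1.2 equiv), EtOAc, 0 °C → rt; then H2O, 50 °C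
Reagents that add atoms: N,N-dimethylformamide CN(C)C=O; water O
Why: Vilsmeier–Haack formylation: the chloroiminium ion attacks the very electron-rich ring once (the iminium product is deactivated) and hydrolysis frees the aldehyde; no stereocentre.

**Step 2**
Reactants: 3 2,4,6-trihydroxybenzaldehyde; 4 geranyl bromide
Product: 5 4-{[(2E)-3,7-dimethylocta-2,6-dien-1-yl]oxy}-2,6-dihydroxybenzaldehyde
Conditions: 4 (1.0 equiv), K2CO3 (1.05 equiv), DMF, 0 °C → rt
Reagents that add atoms: none
Why: Williamson ether synthesis: the para hydroxyl is the most acidic and is not tied up in the hydrogen bond to the formyl group, so one equivalent of base and bromide etherifies O-4 by SN2 with the E-alkene intact, leaving a C2v-symmetric dihydroxyaldehyde.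

**Step 3 (key step)**
Reactants: 5 4-{[(2E)-3,7-dimethylocta-2,6-dien-1-yl]oxy}-2,6-dihydroxybenzaldehyde
Product: 7 5-hydroxy-7-geranyloxycoumarin (7-{[(2E)-3,7-dimethylocta-2,6-dien-1-yl]oxy}-5-hydroxy-2H-chromen-2-one), via ester ylide 6 (not isolated)
Conditions: Ph3P=C=C=O (1.05 equiv, slow addition), toluene (0.02 M), rt → 60 °C
Reagents that add atoms: (triphenylphosphoranylidene)ketene O=C=C=P(c1ccccc1)(c1ccccc1)c1ccccc1
Why: Bestmann ketenylidene-ylide cascade: either of the two homotopic phenols adds to the cumulated ylide to give the acyl ylide, whose intramolecular Wittig reaction with the ortho formyl group closes the pyranone (cis alkene enforced by the ring) and breaks the mirror symmetry, so only the 7-ether/5-phenol isomer can form.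

**Step 4**
Reactants: 7 5-hydroxy-7-geranyloxycoumarin
Product: 8 5-hydroxy-7-{[(2E,6E)-8-hydroxy-3,7-dimethylocta-2,6-dien-1-yl]oxy}-2H-chromen-2-one
Conditions: SeO2 (0.4 equiv), t-BuOOH (3 equiv), salicylic acid (0.1 equiv), CH2Cl2, rt
Reagents that add atoms: tert-butyl hydroperoxide CC(C)(C)OO; selenium dioxide O=[Se]=O (catalytic oxygen carrier)
Why: Riley allylic oxidation (ene reaction then [2,3]-sigmatropic shift): the remote 6',7'-alkene is more electron-rich than the 2',3'-alkene bearing the allylic aryloxy group and is oxidised at its (E)-methyl group, so the 6'E geometry is kept.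

**Step 5**
Reactants: 8 5-hydroxy-7-{[(2E,6E)-8-hydroxy-3,7-dimethylocta-2,6-dien-1-yl]oxy}-2H-chromen-2-one
Product: 9 7-{[(2E,6E)-8-bromo-3,7-dimethylocta-2,6-dien-1-yl]oxy}-5-hydroxy-2H-chromen-2-one
Conditions: CBr4 (1.3 equiv), PPh3 (1.3 equiv), CH2Cl2, −20 → 0 °C; used at once
Reagents that add atoms: tetrabromomethane BrC(Br)(Br)Br
Why: Appel reaction: SN2 displacement of the primary allylic alkoxyphosphonium by bromide under neutral conditions, so the free phenol is untouched and there is no allylic transposition.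

**Step 6**
Reactants: 10 2-methylbut-3-yn-2-ol
Product: 11 (3E)-2-methyl-4-(tributylstannyl)but-3-en-2-ol
Conditions: Bu3SnH (1.05 equiv), PdCl2(PPh3)2 (2 mol%), THF, 0 °C → rt
Reagents that add atoms: tributyltin hydride CCCC[SnH](CCCC)CCCC
Why: Palladium-catalysed syn-hydrostannation: the bulky tertiary carbinol sends tin to the terminal carbon and cis addition of H and Sn gives the E-vinylstannane.

**Step 7**
Reactants: 9 7-{[(2E,6E)-8-bromo-3,7-dimethylocta-2,6-dien-1-yl]oxy}-5-hydroxy-2H-chromen-2-one; 11 (3E)-2-methyl-4-(tributylstannyl)but-3-en-2-ol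
Product: 12 5-hydroxy-7-{[(2E,6E,9E)-11-hydroxy-3,7,11-trimethyldodeca-2,6,9-trien-1-yl]oxy}-2H-chromen-2-one
Conditions: Pd2(dba)3 (2.5 mol%), AsPh3 (10 mol%), THF, 45 °C
Reagents that add atoms: none
Why: Stille allyl–alkenyl coupling: zerovalent palladium ionises the allylic bromide and the alkenyl group is transferred with retention to the less hindered CH2 terminus under base-free conditions (free phenol tolerated), giving the skipped E,E,E-triene.

**Step 8**
Reactants: 12 5-hydroxy-7-{[(2E,6E,9E)-11-hydroxy-3,7,11-trimethyldodeca-2,6,9-trien-1-yl]oxy}-2H-chromen-2-one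
Product: 14 target (5-hydroxy-7-{[(2E,6E,9S,10R)-9,10,11-trihydroxy-3,7,11-trimethyldodeca-2,6-dien-1-yl]oxy}-2H-chromen-2-one), via diamine-chelated osmate ester 13 (not isolated)
Conditions: OsO4 (1.05 equiv), N,N'-bis(3,3-dimethylbutyl)-2,2'-bipyrrolidine (2.2 equiv; the antipode that gives the drawn 9'S,10'R configuration), CH2Cl2, −78 °C; then aq. Na2SO3, THF, 40 °C
Reagents that add atoms: osmium tetroxide O=[Os](=O)(=O)=O
Why: Proposed new method: the only free allylic hydroxyl hydrogen-bonds to an oxo ligand of the OsO4·diamine complex and steers the [3+2] osmylation to the E-9',10'-alkene ahead of the two unassisted trisubstituted alkenes and the electron-poor pyranone alkene, while the C2-symmetric diamine selects the 9'Si,10'Re face, so suprafacial delivery of both oxygens to the E-alkene gives the threo (9'S,10'R) diol; the closest known reactions are the OsO4·TMEDA hydroxyl-directed dihydroxylation of allylic alcohols and the stoichiometric chiral-diamine OsO4 dihydroxylation of E-alkenes.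

**Compound list**
1 | phloroglucinol (benzene-1,3,5-triol) | Oc1cc(O)cc(O)c1 | starting material
2 | (2,4,6-trihydroxybenzylidene)dimethyliminium chloride | C[N+](C)=Cc1c(O)cc(O)cc1O.[Cl-] | intermediate
3 | 2,4,6-trihydroxybenzaldehyde | O=Cc1c(O)cc(O)cc1O | intermediate
4 | geranyl bromide ((2E)-1-bromo-3,7-dimethylocta-2,6-diene) | CC(C)=CCC/C(C)=C/CBr | starting material
5 | 4-{[(2E)-3,7-dimethylocta-2,6-dien-1-yl]oxy}-2,6-dihydroxybenzaldehyde | O=Cc1c(O)cc(OC/C=C(\C)CCC=C(C)C)cc1O | intermediate
6 | 2-formyl-3-hydroxy-5-{[(2E)-3,7-dimethylocta-2,6-dien-1-yl]oxy}phenyl (triphenylphosphoranylidene)acetate | O=Cc1c(O)cc(OC/C=C(\C)CCC=C(C)C)cc1OC(=O)C=P(c1ccccc1)(c1ccccc1)c1ccccc1 | intermediate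
7 | 7-{[(2E)-3,7-dimethylocta-2,6-dien-1-yl]oxy}-5-hydroxy-2H-chromen-2-one | O=c1ccc2c(O)cc(OC/C=C(\C)CCC=C(C)C)cc2o1 | intermediate
8 | 5-hydroxy-7-{[(2E,6E)-8-hydroxy-3,7-dimethylocta-2,6-dien-1-yl]oxy}-2H-chromen-2-one | O=c1ccc2c(O)cc(OC/C=C(\C)CC/C=C(\C)CO)cc2o1 | intermediate
9 | 7-{[(2E,6E)-8-bromo-3,7-dimethylocta-2,6-dien-1-yl]oxy}-5-hydroxy-2H-chromen-2-one | O=c1ccc2c(O)cc(OC/C=C(\C)CC/C=C(\C)CBr)cc2o1 | intermediate
10 | 2-methylbut-3-yn-2-ol | CC(C)(O)C#C | starting material
11 | (3E)-2-methyl-4-(tributylstannyl)but-3-en-2-ol | CCCC[Sn](CCCC)(CCCC)/C=C/C(C)(C)O | intermediate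
12 | 5-hydroxy-7-{[(2E,6E,9E)-11-hydroxy-3,7,11-trimethyldodeca-2,6,9-trien-1-yl]oxy}-2H-chromen-2-one | O=c1ccc2c(O)cc(OC/C=C(\C)CC/C=C(\C)C/C=C/C(C)(C)O)cc2o1 | intermediate
13 | cyclic (9'S,10'R)-9',10'-osmate ester of hexavalent osmium (chelating diamine not drawn) | O=c1ccc2c(O)cc(OC/C=C(\C)CC/C=C(\C)C[C@@H]3O[Os](=O)(=O)O[C@H]3C(C)(C)O)cc2o1 | intermediate
14 | 5-hydroxy-7-{[(2E,6E,9S,10R)-9,10,11-trihydroxy-3,7,11-trimethyldodeca-2,6-dien-1-yl]oxy}-2H-chromen-2-one | C/C(=C\COc1cc(O)c2ccc(=O)oc2c1)CC/C=C(\C)C[C@H](O)[C@@H](O)C(C)(C)O | target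

**Step count and risks**
Total step count: 8. Longest linear sequence: 7 steps (1 → 3 → 5 → 7 → 8 → 9 → 12 → 14); stannane 11 is made in one step on a side arm.

The three steps most likely to fail:

- Step 8: the combination of hydroxyl direction with a chiral diamine is unprecedented, and the isolated 6',7'-alkene is the intrinsically more reactive site. The fallback gives up reagent control and resolves. It sets out from 12: OsO4 with TMEDA in CH2Cl2 at −78 °C (the established hydroxyl-directed protocol), followed by the same sulfite work-up, proceeds through the TMEDA-chelated osmate ester as a racemate, whose mirror-image half is the (9'R,10'S) osmate ester F4. This gives the threo triol as a 1:1 mixture of 14 and its enantiomer, the (9'R,10'S)-triol F5. Preparative chromatography on a chiral stationary phase removes F5 and the route is back at 14.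

- Step 4: SeO2 oxidation next to a free phenol is likely to give modest conversion and some over-oxidation to the enal. The fallback functionalises C8' through the alkene instead of the C–H bond. It sets out from 7: mCPBA (NaHCO3, CH2Cl2, 0 °C) epoxidises the electron-rich 6',7'-alkene to the racemic 6',7'-epoxide F2. Al(OiPr)3 in toluene at 110 °C isomerises it to the racemic 6'-hydroxy-7'-methylene allylic alcohol F3. PBr3 in Et2O at −10 °C then introduces bromide with allylic transposition; the stereocentre is lost and the thermodynamically preferred E-trisubstituted alkene forms. The product is 9, where the route resumes at the Stille coupling.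

- Step 3: the second phenol can trap ylide, intermolecular Wittig reaction can compete, and the step depends on clean mono-O-alkylation in step 2. The fallback builds the pyranone first. It sets out from 1: propiolic acid, Pd(OAc)2 (1 mol%), CF3CO2H, rt (hydroarylation then lactonisation) gives 5,7-dihydroxycoumarin F1 in one step. Then 4 (1.0 equiv) and K2CO3 (1.0 equiv) in acetone etherify mainly the more acidic, less hindered 7-OH. After chromatographic removal of the 5-O- and bis-ethers the route is back at 7.

**Further compounds**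
F1 | step 3 | 5,7-dihydroxycoumarin | O=c1ccc2c(O)cc(O)cc2o1
F2 | step 4 | 7-{[(2E)-5-(3,3-dimethyloxiran-2-yl)-3-methylpent-2-en-1-yl]oxy}-5-hydroxy-2H-chromen-2-one (racemic) | O=c1ccc2c(O)cc(OC/C=C(\C)CCC3OC3(C)C)cc2o1
F3 | step 4 | 5-hydroxy-7-{[(2E)-6-hydroxy-3,7-dimethylocta-2,7-dien-1-yl]oxy}-2H-chromen-2-one (racemic) | O=c1ccc2c(O)cc(OC/C=C(\C)CCC(O)C(C)=C)cc2o1
F4 | step 8 | cyclic (9'R,10'S)-9',10'-osmate ester of hexavalent osmium (TMEDA not drawn) | O=c1ccc2c(O)cc(OC/C=C(\C)CC/C=C(\C)C[C@H]3O[Os](=O)(=O)O[C@@H]3C(C)(C)O)cc2o1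
F5 | step 8 | 5-hydroxy-7-{[(2E,6E,9R,10S)-9,10,11-trihydroxy-3,7,11-trimethyldodeca-2,6-dien-1-yl]oxy}-2H-chromen-2-one | O=c1ccc2c(O)cc(OC/C=C(\C)CC/C=C(\C)C[C@@H](O)[C@H](O)C(C)(C)O)cc2o1
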